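**Retrosynthetic overview**
- The C12–C15 chain is cut at C13=C14 (HWE on a C13 methyl ketone) and at C11=C12 (Wittig on a C11 aldehyde); the C18 acetate comes from a TIPS ether and the C15 acid from an allyl ester.
- Feature: in ring B (C5–C10) the methyl-bearing tertiary carbinol carbon C8 lies para to C5; with an oxygen between them, C5–C6–C7–C8(C17) is the diene of a 2-methylfuran locked in a 7-oxanorbornene.
- The 8α-OH/5α-H pair is therefore traced to a C5–O–C8 bridge: C5–O is cut by SN2′ hydride delivered from the C11 alkoxide, and the resulting Δ5 alkene is hydrogenated from the α face.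
- Key disconnection: C5–C10 and C8–C9 by intramolecular furan Diels–Alder reaction of (E)-enoate 17; ring A (through the tether) and ring B (through the cycloaddition) form in the same step.
- Precursor 17 comes from 2-methylfuran and diethyl methylmalonate (C4 quaternary centre, lipase desymmetrisation), a Wittig C3–C2 coupling and an HWE reaction.

Key step: step 12

Assumption: the lipase in step 3 is taken to acylate the enantiotopic hydroxymethyl arm that gives (R)-5; lipases of the opposite preference exist if it does not.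

Step 1
Reactants: 1 2-methylfuran; 2 diethyl methylmalonate
Product: 3 diethyl 2-methyl-2-(5-methylfuran-2-yl)malonate
Conditions: Mn(OAc)3·2H2O (2.2 equiv), NaOAc, AcOH, 60 °C, excess 1
Reagents that add atoms: none
Why: Mn(III)-mediated oxidative radical malonylation, in which the electrophilic tertiary malonyl radical adds to the free α-position of the furan and the adduct radical is oxidised and rearomatised, giving the future C4 with C19 and both CH2O precursors.

Step 2
Reactants: 3 diethyl 2-methyl-2-(5-methylfuran-2-yl)malonate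
Product: 4 2-methyl-2-(5-methylfuran-2-yl)propane-1,3-diol
Conditions: LiAlH4, THF, 0 °C → rt
Reagents that add atoms: none
Why: Hydride reduction of both esters gives the prochiral 1,3-diol, and the furan is inert to LiAlH4.

Step 3
Reactants: 4 2-methyl-2-(5-methylfuran-2-yl)propane-1,3-diol
Product: 5 (R)-3-hydroxy-2-methyl-2-(5-methylfuran-2-yl)propyl acetate
Conditions: vinyl acetate, Pseudomonas cepacia lipase, t-BuOMe, 25 °C
Reagents that add atoms: vinyl acetate CC(=O)OC=C
Why: Lipase-catalysed enantiotopos-selective transesterification (desymmetrisation) of a 2-aryl-2-methylpropane-1,3-diol-type substrate with an irreversible acyl donor should set the C4 configuration.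

Step 4
Reactants: 5 (R)-3-hydroxy-2-methyl-2-(5-methylfuran-2-yl)propyl acetate
Product: 6 (S)-2-methyl-2-(5-methylfuran-2-yl)-3-(triisopropylsilyloxy)propyl acetate
Conditions: TIPSOTf, 2,6-lutidine, CH2Cl2, −78 → 0 °C
Reagents that add atoms: triisopropylsilyl trifluoromethanesulfonate CC(C)[Si](C(C)C)(C(C)C)OS(=O)(=O)C(F)(F)F
Why: Fast silylation of the free neopentyl hydroxyl with a weak hindered base avoids 1,3-acetyl migration, which would erode the enantiomeric purity.

Step 5
Reactants: 6 (S)-2-methyl-2-(5-methylfuran-2-yl)-3-(triisopropylsilyloxy)propyl acetate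
Product: 7 (S)-2-methyl-2-(5-methylfuran-2-yl)-3-(triisopropylsilyloxy)propan-1-ol
Conditions: K2CO3 (cat.), MeOH, 0 °C → rt
Reagents that add atoms: none
Why: Base-catalysed methanolysis removes the acetate, and the bulky TIPS ether should not undergo O→O migration, so the C4 configuration is kept.

Step 6
Reactants: 7 (S)-2-methyl-2-(5-methylfuran-2-yl)-3-(triisopropylsilyloxy)propan-1-ol
Product: 8 (S)-2-methyl-2-(5-methylfuran-2-yl)-3-(triisopropylsilyloxy)propanal
Conditions: DMP, CH2Cl2, rt
Reagents that add atoms: none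
Why: Periodinane oxidation under near-neutral conditions tolerates the electron-rich furan, and the aldehyde has no α-hydrogen and cannot epimerise.

Step 7
Reactants: 9 2-(2-bromoethyl)-2-methyl-1,3-dioxolane
Product: 10 [2-(2-methyl-1,3-dioxolan-2-yl)ethyl]triphenylphosphonium bromide
Conditions: PPh3, MeCN, reflux
Reagents that add atoms: triphenylphosphine c1ccc(cc1)P(c1ccccc1)c1ccccc1
Why: SN2 quaternisation of the phosphine by the primary bromide, with the ketal masking the future C10 carbonyl.

Step 8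
Reactants: 8 (S)-2-methyl-2-(5-methylfuran-2-yl)-3-(triisopropylsilyloxy)propanal; 10 [2-(2-methyl-1,3-dioxolan-2-yl)ethyl]triphenylphosphonium bromide
Product: 12 triisopropyl{[(2S,3Z)-2-methyl-2-(5-methylfuran-2-yl)-5-(2-methyl-1,3-dioxolan-2-yl)pent-3-en-1-yl]oxy}silane, via phosphonium ylide 11 (not isolated)
Conditions: KHMDS, THF, −78 °C; then 8, −78 °C → rt
Reagents that add atoms: none
Why: Wittig olefination of the non-enolisable aldehyde with a non-stabilised ylide joins C3 to C2; the (Z) geometry is of no consequence because the alkene is saturated next.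

Step 9
Reactants: 12 triisopropyl{[(2S,3Z)-2-methyl-2-(5-methylfuran-2-yl)-5-(2-methyl-1,3-dioxolan-2-yl)pent-3-en-1-yl]oxy}silane
Product: 13 triisopropyl{[(2S)-2-methyl-2-(5-methylfuran-2-yl)-5-(2-methyl-1,3-dioxolan-2-yl)pentyl]oxy}silane
Conditions: H2 (4 bar), RhCl(PPh3)3 (5 mol %), toluene/EtOH, rt
Reagents that add atoms: none
Why: Homogeneous rhodium-catalysed hydrogenation reduces the cis-disubstituted alkene and leaves the furan, ketal and silyl ether untouched.

Step 10
Reactants: 13 triisopropyl{[(2S)-2-methyl-2-(5-methylfuran-2-yl)-5-(2-methyl-1,3-dioxolan-2-yl)pentyl]oxy}silane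
Product: 14 (6S)-6-methyl-6-(5-methylfuran-2-yl)-7-(triisopropylsilyloxy)heptan-2-one
Conditions: PPTS (cat.), acetone/H2O, 50 °C
Reagents that add atoms: water O
Why: Mild acid-catalysed ketal hydrolysis, which a 2,5-dialkylfuran and a primary TIPS ether tolerate.

Step 11
Reactants: 14 (6S)-6-methyl-6-(5-methylfuran-2-yl)-7-(triisopropylsilyloxy)heptan-2-one; 15 trimethyl phosphonoacetate
Product: 17 methyl (2E,7S)-3,7-dimethyl-7-(5-methylfuran-2-yl)-8-(triisopropylsilyloxy)oct-2-enoate, via sodium phosphonate carbanion 16 (not isolated)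
Conditions: NaH, THF, 0 °C; then 14, reflux; chromatographic removal of the (Z) isomer
Reagents that add atoms: none
Why: Horner–Wadsworth–Emmons olefination of the methyl ketone should favour the (E)-trisubstituted enoate; the (Z) isomer, which would lead to the C9 epimer, is removed by chromatography.

Step 12
Reactants: 17 methyl (2E,7S)-3,7-dimethyl-7-(5-methylfuran-2-yl)-8-(triisopropylsilyloxy)oct-2-enoate
Product: 18 methyl 5α,8α-epoxy-18-(triisopropylsilyloxy)-12,13,14,15,16-pentanorlabd-6-en-11-oate (4α-CH2OTIPS; 4β-CH3; 10β-CH3; 9α-H; ester endo)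
Conditions: 1.5 GPa, CH2Cl2, BHT (cat.), 30 °C; decompression at 0 °C, solution used cold at once
Reagents that add atoms: none
Why: Proposed new method: a thermal, high-pressure intramolecular furan [4+2] cycloaddition in which C5 and C8 of the 2-methylfuran (diene) bond to C10 and C9 of the tethered (E)-β,β-disubstituted enoate (dienophile) in a concerted, asynchronous process; the closest known reaction type is the pressure- or Lewis-acid-promoted intramolecular Diels–Alder reaction of furans with tethered acrylates and crotonates, which has not been shown to join a bridgehead carbon flanked by a quaternary centre to a second quaternary carbon. Ring A closes through the four-atom tether (C4–C3–C2–C1) in the exo mode, tether syn to the oxygen bridge, the only mode a short tether permits, and ring B is formed by the cycloaddition itself as the 7-oxanorbornene with the ester endo. C5 and C8 are set together by suprafacial addition across the furan, C10 (C20 anti to the bridge) by the exo tether, C9 by the (E) geometry, which keeps C20 and CO2Me cis, and the sense of all four relative to C4 by a chair-like ring A in which the larger CH2OTIPS arm is pseudo-equatorial and the C19 methyl pseudo-axial. The step needs conversion against a slow rate and an unfavourable equilibrium: 1.5 GPa is chosen because both the activation volume and the reaction volume of a Diels–Alder reaction are strongly negative, and the gem-disubstituted C4 favours the reactive rotamer. It also needs facial selectivity, which rests only on the size difference between CH3 and CH2OTIPS at C4; an unwanted facial isomer can be returned to 17 by thermal cycloreversion. The adduct is kept cold and taken on at once because it can revert at ambient pressure.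

Step 13
Reactants: 18 methyl 5α,8α-epoxy-18-(triisopropylsilyloxy)-12,13,14,15,16-pentanorlabd-6-en-11-oate
Product: 20 18-(triisopropylsilyloxy)-12,13,14,15,16-pentanorlabd-5-ene-8α,11-diol, via 11-hydroxy oxanorbornene 19 (not isolated)
Conditions: LiAlH4 (4 equiv), THF, 0 °C, then 45 °C; aqueous NaOH work-up
Reagents that add atoms: none
Why: Ester reduction is followed by hydroxyl-directed SN2′ hydride opening of the 7-oxanorbornene (a mode known for endo-hydroxyl-bearing 7-oxanorbornenes with LiAlH4): the endo C11 alkoxyaluminium hydride lies under C7 and delivers hydride there, the double bond moves to C5=C6 and the strained C5–O bond is expelled, so the bridge oxygen stays on C8 as the 8α-hydroxyl, whereas an undirected hydrometalation would place the metal on the less hindered C7 and cut C8–O.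

Step 14
Reactants: 20 18-(triisopropylsilyloxy)-12,13,14,15,16-pentanorlabd-5-ene-8α,11-diol
Product: 21 18-(triisopropylsilyloxy)-12,13,14,15,16-pentanorlabdane-8α,11-diol
Conditions: [Ir(cod)(PCy3)(py)]PF6 (10 mol %), H2 (10 bar), CH2Cl2, rt
Reagents that add atoms: none
Why: Hydroxyl-directed homogeneous hydrogenation of the trisubstituted Δ5 alkene, in which the catalyst is bound by the 8α-hydroxyl on the α face while the β face is blocked by the axial C19 and C20 methyl groups, should add hydrogen to C5 from the α face and give the trans-decalin (5α-H).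

Step 15
Reactants: 21 18-(triisopropylsilyloxy)-12,13,14,15,16-pentanorlabdane-8α,11-diol
Product: 22 8α-hydroxy-18-(triisopropylsilyloxy)-12,13,14,15,16-pentanorlabdan-11-al
Conditions: TEMPO (10 mol %), PhI(OAc)2, CH2Cl2, rt
Reagents that add atoms: none
Why: Oxoammonium (TEMPO) oxidation is selective for the primary alcohol and stops at the aldehyde; the tertiary 8α-hydroxyl is inert and the equatorial C9 formyl group is the stable epimer.

Step 16
Reactants: 22 8α-hydroxy-18-(triisopropylsilyloxy)-12,13,14,15,16-pentanorlabdan-11-al; 23 1-(triphenylphosphoranylidene)propan-2-one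
Product: 24 (11E)-8α-hydroxy-18-(triisopropylsilyloxy)-14,15-dinorlabd-11-en-13-one
Conditions: toluene, 90 °C
Reagents that add atoms: none
Why: Wittig olefination with a stabilised ylide under neutral conditions (no alkoxide, hence no retro-aldol of the β-hydroxy aldehyde) adds C12, C13 and C16 as the (E)-enone.

Step 17
Reactants: 24 (11E)-8α-hydroxy-18-(triisopropylsilyloxy)-14,15-dinorlabd-11-en-13-one
Product: 25 8α-hydroxy-18-(triisopropylsilyloxy)-14,15-dinorlabdan-13-one
Conditions: H2 (1 atm), Pd/C, EtOAc, rt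
Reagents that add atoms: none
Why: Heterogeneous hydrogenation saturates the conjugated C11=C12 bond and leaves the ketone, silyl ether and tertiary alcohol untouched.

Step 18
Reactants: 25 8α-hydroxy-18-(triisopropylsilyloxy)-14,15-dinorlabdan-13-one; 26 allyl diethylphosphonoacetate
Product: 28 allyl (13E)-8α-hydroxy-18-(triisopropylsilyloxy)labd-13-en-15-oate, via sodium phosphonate carbanion 27 (not isolated)
Conditions: NaH, THF, 0 °C; then 25, 60 °C; chromatographic removal of the (13Z) isomer
Reagents that add atoms: none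
Why: Horner–Wadsworth–Emmons olefination of the methyl ketone builds C13=C14 with the (E) isomer expected to predominate, and the allyl ester is chosen so that C15 can later be freed without touching the C18 acetate.

Step 19
Reactants: 28 allyl (13E)-8α-hydroxy-18-(triisopropylsilyloxy)labd-13-en-15-oate
Product: 29 allyl (13E)-8α,18-dihydroxylabd-13-en-15-oate
Conditions: TBAF, AcOH, THF, rt → 40 °C
Reagents that add atoms: none
Why: Fluoride-mediated desilylation buffered with acetic acid frees the neopentyl C18 alcohol without hydrolysing the allyl ester or dehydrating the tertiary alcohol.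

Step 20
Reactants: 29 allyl (13E)-8α,18-dihydroxylabd-13-en-15-oate
Product: 30 allyl (13E)-18-acetoxy-8α-hydroxylabd-13-en-15-oate
Conditions: Ac2O, pyridine, CH2Cl2, 0 °C → rt (no DMAP)
Reagents that add atoms: acetic anhydride CC(=O)OC(C)=O
Why: Acylation without a nucleophilic catalyst acetylates only the primary C18 hydroxyl, since the hindered tertiary 8α-hydroxyl does not react under these conditions.

Step 21
Reactants: 30 allyl (13E)-18-acetoxy-8α-hydroxylabd-13-en-15-oate
Product: 31 (13E)-18-acetoxy-8α-hydroxylabd-13-en-15-oic acid (CNP0077667.1)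
Conditions: Pd(PPh3)4 (5 mol %), morpholine, THF, rt
Reagents that add atoms: none
Why: Pd(0)-catalysed allyl transfer to the amine (Tsuji–Trost deallylation) liberates the C15 acid under neutral conditions that leave the acetate, the tertiary alcohol and the (E)-enoate intact.

**Compound list**
1 | 2-methylfuran | Cc1ccco1 | starting material
2 | diethyl methylmalonate | CCOC(=O)C(C)C(=O)OCC | starting material
3 | diethyl 2-methyl-2-(5-methylfuran-2-yl)malonate | CCOC(=O)C(C)(c1ccc(C)o1)C(=O)OCC | intermediate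
4 | 2-methyl-2-(5-methylfuran-2-yl)propane-1,3-diol | Cc1ccc(o1)C(C)(CO)CO | intermediate
5 | (R)-3-hydroxy-2-methyl-2-(5-methylfuran-2-yl)propyl acetate | Cc1ccc(o1)[C@](C)(CO)COC(C)=O | intermediate
6 | (S)-2-methyl-2-(5-methylfuran-2-yl)-3-(triisopropylsilyloxy)propyl acetate | Cc1ccc(o1)[C@](C)(CO[Si](C(C)C)(C(C)C)C(C)C)COC(C)=O | intermediate
7 | (S)-2-methyl-2-(5-methylfuran-2-yl)-3-(triisopropylsilyloxy)propan-1-ol | Cc1ccc(o1)[C@](C)(CO[Si](C(C)C)(C(C)C)C(C)C)CO | intermediate
8 | (S)-2-methyl-2-(5-methylfuran-2-yl)-3-(triisopropylsilyloxy)propanal | Cc1ccc(o1)[C@](C)(CO[Si](C(C)C)(C(C)C)C(C)C)C=O | intermediate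
9 | 2-(2-bromoethyl)-2-methyl-1,3-dioxolane | CC1(CCBr)OCCO1 | starting material
10 | [2-(2-methyl-1,3-dioxolan-2-yl)ethyl]triphenylphosphonium bromide | CC1(CC[P+](c2ccccc2)(c2ccccc2)c2ccccc2)OCCO1.[Br-] | intermediate
11 | triphenyl[2-(2-methyl-1,3-dioxolan-2-yl)ethylidene]phosphorane (ylide, not isolated) | CC1(CC=P(c2ccccc2)(c2ccccc2)c2ccccc2)OCCO1 | intermediate
12 | triisopropyl{[(2S,3Z)-2-methyl-2-(5-methylfuran-2-yl)-5-(2-methyl-1,3-dioxolan-2-yl)pent-3-en-1-yl]oxy}silane | Cc1ccc(o1)[C@](C)(CO[Si](C(C)C)(C(C)C)C(C)C)/C=C\CC2(C)OCCO2 | intermediate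
13 | triisopropyl{[(2S)-2-methyl-2-(5-methylfuran-2-yl)-5-(2-methyl-1,3-dioxolan-2-yl)pentyl]oxy}silane | Cc1ccc(o1)[C@](C)(CO[Si](C(C)C)(C(C)C)C(C)C)CCCC2(C)OCCO2 | intermediate
14 | (6S)-6-methyl-6-(5-methylfuran-2-yl)-7-(triisopropylsilyloxy)heptan-2-one | Cc1ccc(o1)[C@](C)(CO[Si](C(C)C)(C(C)C)C(C)C)CCCC(C)=O | intermediate
15 | trimethyl phosphonoacetate | COC(=O)CP(=O)(OC)OC | starting material
16 | sodium (dimethoxyphosphoryl)(methoxycarbonyl)methanide (not isolated) | COC(=O)[CH-]P(=O)(OC)OC.[Na+] | intermediate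
17 | methyl (2E,7S)-3,7-dimethyl-7-(5-methylfuran-2-yl)-8-(triisopropylsilyloxy)oct-2-enoate | Cc1ccc(o1)[C@](C)(CO[Si](C(C)C)(C(C)C)C(C)C)CCC/C(C)=C/C(=O)OC | intermediate
18 | methyl 5α,8α-epoxy-18-(triisopropylsilyloxy)-12,13,14,15,16-pentanorlabd-6-en-11-oate | CC(C)[Si](C(C)C)(C(C)C)OC[C@]1(C)CCC[C@]2(C)[C@@H](C(=O)OC)[C@@]3(C)C=C[C@@]12O3 | intermediate
19 | 5α,8α-epoxy-18-(triisopropylsilyloxy)-12,13,14,15,16-pentanorlabd-6-en-11-ol (formed as its aluminium alkoxide, not isolated) | CC(C)[Si](C(C)C)(C(C)C)OC[C@]1(C)CCC[C@]2(C)[C@@H](CO)[C@@]3(C)C=C[C@@]12O3 | intermediate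
20 | 18-(triisopropylsilyloxy)-12,13,14,15,16-pentanorlabd-5-ene-8α,11-diol | CC(C)[Si](C(C)C)(C(C)C)OC[C@]1(C)CCC[C@]2(C)[C@@H](CO)[C@](C)(O)CC=C12 | intermediate
21 | 18-(triisopropylsilyloxy)-12,13,14,15,16-pentanorlabdane-8α,11-diol | CC(C)[Si](C(C)C)(C(C)C)OC[C@]1(C)CCC[C@]2(C)[C@@H](CO)[C@](C)(O)CC[C@@H]12 | intermediate
22 | 8α-hydroxy-18-(triisopropylsilyloxy)-12,13,14,15,16-pentanorlabdan-11-al | CC(C)[Si](C(C)C)(C(C)C)OC[C@]1(C)CCC[C@]2(C)[C@@H](C=O)[C@](C)(O)CC[C@@H]12 | intermediate
23 | 1-(triphenylphosphoranylidene)propan-2-one | CC(=O)C=P(c1ccccc1)(c1ccccc1)c1ccccc1 | starting material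
24 | (11E)-8α-hydroxy-18-(triisopropylsilyloxy)-14,15-dinorlabd-11-en-13-one | CC(C)[Si](C(C)C)(C(C)C)OC[C@]1(C)CCC[C@]2(C)[C@@H](/C=C/C(C)=O)[C@](C)(O)CC[C@@H]12 | intermediate
25 | 8α-hydroxy-18-(triisopropylsilyloxy)-14,15-dinorlabdan-13-one | CC(C)[Si](C(C)C)(C(C)C)OC[C@]1(C)CCC[C@]2(C)[C@@H](CCC(C)=O)[C@](C)(O)CC[C@@H]12 | intermediate
26 | allyl diethylphosphonoacetate | CCOP(=O)(CC(=O)OCC=C)OCC | starting material
27 | sodium (allyloxycarbonyl)(diethoxyphosphoryl)methanide (not isolated) | C=CCOC(=O)[CH-]P(=O)(OCC)OCC.[Na+] | intermediate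
28 | allyl (13E)-8α-hydroxy-18-(triisopropylsilyloxy)labd-13-en-15-oate | CC(C)[Si](C(C)C)(C(C)C)OC[C@]1(C)CCC[C@]2(C)[C@@H](CC/C(C)=C/C(=O)OCC=C)[C@](C)(O)CC[C@@H]12 | intermediate
29 | allyl (13E)-8α,18-dihydroxylabd-13-en-15-oate | OC[C@]1(C)CCC[C@]2(C)[C@@H](CC/C(C)=C/C(=O)OCC=C)[C@](C)(O)CC[C@@H]12 | intermediate
30 | allyl (13E)-18-acetoxy-8α-hydroxylabd-13-en-15-oate | CC(=O)OC[C@]1(C)CCC[C@]2(C)[C@@H](CC/C(C)=C/C(=O)OCC=C)[C@](C)(O)CC[C@@H]12 | intermediate
31 | (13E)-18-acetoxy-8α-hydroxylabd-13-en-15-oic acid (CNP0077667.1) | CC(=O)OC[C@]1(C)CCC[C@]2(C)[C@@H](CC/C(C)=C/C(=O)O)[C@](C)(O)CC[C@@H]12 | target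

**Step count and risks**

Total step count: 21. Longest linear sequence: 20 steps (steps 1–6 and 8–21; step 7 prepares the phosphonium salt).

Steps most likely to fail:

1. Step 12 (bears the new-method label). The cycloaddition may be too slow or thermodynamically uphill even under pressure, the adduct may revert on decompression, or the C4 centre may discriminate poorly between the two diene faces. The fallback uses known chemistry and runs from 8 to 21. The activating carbonyl is moved into the tether as a C1 ketone conjugated to C9=C10; for this substrate class, Lewis-acid-promoted intramolecular furan Diels–Alder reactions that create a quaternary carbon next to the bridgehead are established. Aldehyde 8 is methylenated (Ph3P=CH2, THF) to triisopropyl{[(2S)-2-methyl-2-(5-methylfuran-2-yl)but-3-en-1-yl]oxy}silane F1. Hydrozirconation (Cp2Zr(H)Cl) and ZnBr2-catalysed addition of the alkylzirconium to commercial ethyl (E)-3-methyl-4-oxobut-2-enoate should give ethyl (2E,7S)-4-hydroxy-3,7-dimethyl-7-(5-methylfuran-2-yl)-8-(triisopropylsilyloxy)oct-2-enoate F2. DMP oxidation gives ethyl (2E,7S)-3,7-dimethyl-7-(5-methylfuran-2-yl)-4-oxo-8-(triisopropylsilyloxy)oct-2-enoate F3. MeAlCl2 in CH2Cl2 at −78 °C should close rings A and B to ethyl 5α,8α-epoxy-1-oxo-18-(triisopropylsilyloxy)-12,13,14,15,16-pentanorlabd-6-en-11-oate F4. The C1 oxygen is removed through the enol triflate ethyl 5α,8α-epoxy-18-(triisopropylsilyloxy)-1-(trifluoromethylsulfonyloxy)-12,13,14,15,16-pentanorlabda-1,6-dien-11-oate F5 (KHMDS, PhNTf2, −78 °C) and Pd-catalysed formate reduction (Pd(OAc)2, PPh3, HCO2H, Bu3N) to ethyl 5α,8α-epoxy-18-(triisopropylsilyloxy)-12,13,14,15,16-pentanorlabda-1,6-dien-11-oate F6. LiAlH4 under the conditions of step 13 should give 18-(triisopropylsilyloxy)-12,13,14,15,16-pentanorlabda-1,5-diene-8α,11-diol F7, and the hydrogenation of step 14 saturates both C1=C2 and C5=C6 to give 21.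

2. Step 13. Hydride may not be delivered from the C11 alkoxide (no opening), the alkoxide adduct may undergo cycloreversion on warming, or C8–O may be cut instead of C5–O. The fallback runs from 18 to 21 and fixes the regiochemistry of bridge cleavage with a C7 ketone. Hydroboration–oxidation of 18 (BH3·THF, 0 °C; NaBO3) on the exo face at the less hindered C7 should give methyl 5α,8α-epoxy-7α-hydroxy-18-(triisopropylsilyloxy)-12,13,14,15,16-pentanorlabdan-11-oate F8. DMP gives methyl 5α,8α-epoxy-7-oxo-18-(triisopropylsilyloxy)-12,13,14,15,16-pentanorlabdan-11-oate F9. DBU in CH2Cl2 induces β-elimination, which can only pass through the C6 enolate and therefore cuts C5–O, giving methyl 8α-hydroxy-7-oxo-18-(triisopropylsilyloxy)-12,13,14,15,16-pentanorlabd-5-en-11-oate F10. H2 over Pd/C adds to the enone from the open α face to give methyl 8α-hydroxy-7-oxo-18-(triisopropylsilyloxy)-12,13,14,15,16-pentanorlabdan-11-oate F11. NaBH4 gives methyl 7,8α-dihydroxy-18-(triisopropylsilyloxy)-12,13,14,15,16-pentanorlabdan-11-oate F12. Selective acylation of the secondary hydroxyl (PhOC(S)Cl, pyridine) gives methyl 8α-hydroxy-7-(phenoxythiocarbonyloxy)-18-(triisopropylsilyloxy)-12,13,14,15,16-pentanorlabdan-11-oate F13. Barton–McCombie reduction (Bu3SnH, AIBN, toluene, 80 °C) gives methyl 8α-hydroxy-18-(triisopropylsilyloxy)-12,13,14,15,16-pentanorlabdan-11-oate F14, and LiAlH4 reduces the ester to give 21.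

3. Step 14. The C5=C6 bond lies between two quaternary carbons and may not bind the iridium catalyst, or the catalyst may be captured by the C11 hydroxyl and fail to deliver hydrogen to the α face. The fallback runs from 20 to 21 and makes no new compound: a radical hydrogen-atom-transfer hydrogenation (Mn(dpm)3, PhSiH3, t-BuOOH, i-PrOH, rt) forms the tertiary C5 radical and quenches it from the unhindered α face, which should give the thermodynamically preferred trans ring fusion.

Further compounds
F1 | step 12 | triisopropyl{[(2S)-2-methyl-2-(5-methylfuran-2-yl)but-3-en-1-yl]oxy}silane | Cc1ccc(o1)[C@](C)(CO[Si](C(C)C)(C(C)C)C(C)C)C=C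
F2 | step 12 | ethyl (2E,7S)-4-hydroxy-3,7-dimethyl-7-(5-methylfuran-2-yl)-8-(triisopropylsilyloxy)oct-2-enoate (C4 epimers) | Cc1ccc(o1)[C@](C)(CO[Si](C(C)C)(C(C)C)C(C)C)CCC(O)/C(C)=C/C(=O)OCC
F3 | step 12 | ethyl (2E,7S)-3,7-dimethyl-7-(5-methylfuran-2-yl)-4-oxo-8-(triisopropylsilyloxy)oct-2-enoate | Cc1ccc(o1)[C@](C)(CO[Si](C(C)C)(C(C)C)C(C)C)CCC(=O)/C(C)=C/C(=O)OCC
F4 | step 12 | ethyl 5α,8α-epoxy-1-oxo-18-(triisopropylsilyloxy)-12,13,14,15,16-pentanorlabd-6-en-11-oate | CC(C)[Si](C(C)C)(C(C)C)OC[C@]1(C)CCC(=O)[C@]2(C)[C@@H](C(=O)OCC)[C@@]3(C)C=C[C@@]12O3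
F5 | step 12 | ethyl 5α,8α-epoxy-18-(triisopropylsilyloxy)-1-(trifluoromethylsulfonyloxy)-12,13,14,15,16-pentanorlabda-1,6-dien-11-oate | CC(C)[Si](C(C)C)(C(C)C)OC[C@]1(C)CC=C(OS(=O)(=O)C(F)(F)F)[C@]2(C)[C@@H](C(=O)OCC)[C@@]3(C)C=C[C@@]12O3
F6 | step 12 | ethyl 5α,8α-epoxy-18-(triisopropylsilyloxy)-12,13,14,15,16-pentanorlabda-1,6-dien-11-oate | CC(C)[Si](C(C)C)(C(C)C)OC[C@]1(C)CC=C[C@]2(C)[C@@H](C(=O)OCC)[C@@]3(C)C=C[C@@]12O3
F7 | step 12 | 18-(triisopropylsilyloxy)-12,13,14,15,16-pentanorlabda-1,5-diene-8α,11-diol | CC(C)[Si](C(C)C)(C(C)C)OC[C@]1(C)CC=C[C@]2(C)[C@@H](CO)[C@](C)(O)CC=C12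
F8 | step 13 | methyl 5α,8α-epoxy-7α-hydroxy-18-(triisopropylsilyloxy)-12,13,14,15,16-pentanorlabdan-11-oate | CC(C)[Si](C(C)C)(C(C)C)OC[C@]1(C)CCC[C@]2(C)[C@@H](C(=O)OC)[C@@]3(C)[C@H](O)C[C@@]12O3
F9 | step 13 | methyl 5α,8α-epoxy-7-oxo-18-(triisopropylsilyloxy)-12,13,14,15,16-pentanorlabdan-11-oate | CC(C)[Si](C(C)C)(C(C)C)OC[C@]1(C)CCC[C@]2(C)[C@@H](C(=O)OC)[C@@]3(C)C(=O)C[C@@]12O3
F10 | step 13 | methyl 8α-hydroxy-7-oxo-18-(triisopropylsilyloxy)-12,13,14,15,16-pentanorlabd-5-en-11-oate | CC(C)[Si](C(C)C)(C(C)C)OC[C@]1(C)CCC[C@]2(C)[C@@H](C(=O)OC)[C@](C)(O)C(=O)C=C12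
F11 | step 13 | methyl 8α-hydroxy-7-oxo-18-(triisopropylsilyloxy)-12,13,14,15,16-pentanorlabdan-11-oate | CC(C)[Si](C(C)C)(C(C)C)OC[C@]1(C)CCC[C@]2(C)[C@@H](C(=O)OC)[C@](C)(O)C(=O)C[C@@H]12
F12 | step 13 | methyl 7,8α-dihydroxy-18-(triisopropylsilyloxy)-12,13,14,15,16-pentanorlabdan-11-oate (C7 epimers) | CC(C)[Si](C(C)C)(C(C)C)OC[C@]1(C)CCC[C@]2(C)[C@@H](C(=O)OC)[C@](C)(O)C(O)C[C@@H]12
F13 | step 13 | methyl 8α-hydroxy-7-(phenoxythiocarbonyloxy)-18-(triisopropylsilyloxy)-12,13,14,15,16-pentanorlabdan-11-oate (C7 epimers) | CC(C)[Si](C(C)C)(C(C)C)OC[C@]1(C)CCC[C@]2(C)[C@@H](C(=O)OC)[C@](C)(O)C(OC(=S)Oc3ccccc3)C[C@@H]12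
F14 | step 13 | methyl 8α-hydroxy-18-(triisopropylsilyloxy)-12,13,14,15,16-pentanorlabdan-11-oate | CC(C)[Si](C(C)C)(C(C)C)OC[C@]1(C)CCC[C@]2(C)[C@@H](C(=O)OC)[C@](C)(O)CC[C@@H]12
F0 | step 14 | none | none
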